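**Plan**
- Retrosynthesis: cut the two C7=C8 / C7′=C8′ olefins (two-fold Julia–Kocienski) to the C20 polyene dialdehyde and two identical C10 ring sulfones. Then cut each ring at C2–C3 and C5–C6 into methyl but-2-ynoate (C3–C4=C5–Me, a 1,3-bis-electrophile) and di-tert-butyl 3,3-dimethylglutarate (C2–C1(Me)2–C6 with C7 attached, a 1,3-bis-nucleophile).
- Enabling feature: the quaternary gem-dimethyl C1 sits between C2 and C6, so the C2–C1–C6 unit is a symmetric glutarate that cannot enolise through C1 or aromatise. The 3-oxy-4-ene-5-methyl array C3–C4=C5 is the acyl carbon / β-carbon pair of an alkynoate.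
- Forward: esterification, then one Michael–Dieckmann [3+3] annulation builds the cyclohexene ring (the only ring-forming step; both rings of the target come from this intermediate). C7 is then taken from ester to sulfone, both rings are joined to the C20 chain in one double olefination, and desilylation comes last.
- Stereochemistry: C3 and C6 of both rings come from one ketoreductase dynamic kinetic resolution of the racemic, C6-labile keto ester. C7=C8 (E) comes from the Julia–Kocienski step with thermal equilibration; the other E olefins are bought with the dialdehyde.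
- Helpers: the tert-butoxycarbonyl group on C2 (makes C2 a nucleophile, leaves in step 3) and the ketone oxidation level at C3 (reduced in step 4).

Key step: step 2

Remark: atom labels C1–C7 in the explanations follow carotenoid numbering (C1 = CMe2, C2 = CH2, C3 = carbinol carbon, C4=C5(Me), C6 = ring CH, C7 = first chain carbon).
Remark: crocetindialdehyde (17) is taken as a purchasable C20 building block; LDA and KHMDS are used as purchased solutions.

Step 1
Reactants: 1 3,3-dimethylpentanedioic acid (3,3-dimethylglutaric acid)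
Product: 2 di-tert-butyl 3,3-dimethylpentanedioate
Conditions: isobutene (excess), conc. H2SO4 (cat.), CH2Cl2, pressure bottle, rt
Reagents that add atoms: isobutene (2-methylpropene), CC(C)=C
Why: Acid-catalysed addition of both carboxylic acid groups to isobutene (tert-butyl ester formation) is standard for diacids and gives an enolisable diester whose ester carbonyls are poor acyl acceptors; no stereocentre is involved.

Step 2
Reactants: 2 di-tert-butyl 3,3-dimethylpentanedioate; 3 methyl but-2-ynoate
Product: 5 di-tert-butyl 2,2,4-trimethyl-6-oxocyclohex-4-ene-1,3-dicarboxylate (stereoisomer mixture), via Michael adduct triester 4 (not isolated)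
Conditions: LDA (2.2 equiv), THF, −78 °C; 3 (1.0 equiv), −78 → 0 °C; t-BuOH (1 equiv), 50 °C; aq. NH4Cl
Reagents that add atoms: none
Why: One enolate terminus of the dilithium bis-enolate of 2 (future C6) adds in conjugate fashion to the β-carbon of ynoate 3 (C5–C6 bond), proton shuffling gives the delocalised anion of 4 in which C4=C5 can adopt the geometry with C3 cis to C6, and the second tert-butyl ester enolate (C2) then attacks the methyl ester carbon C3 with loss of methoxide (C2–C3 bond), the sequence being driven by deprotonation of the β-keto ester formed. The closest known reaction type is the Michael–Claisen (Dieckmann) [3+3] annulation used for dimedone and other cyclohexane-1,3-diones, run here with an alkynoate so that the C4=C5 enone survives. The ring closes by a 6-(enolexo)-exo-trig Dieckmann acylation; should C-acylation precede conjugate addition, the same ring would arise by 6-endo-dig closure. The two new stereocentres (C2 and C6) are not controlled and need not be, because C2 loses its ester in step 3 and C6 is epimerisable and is set in step 4. The step needs the glutarate to act only as bis-nucleophile and C3 to be the only acyl acceptor: the tert-butyl esters of 2 are poor acyl acceptors, which suppresses the competing Claisen closure of the C4 carbanion of 4 onto a glutarate carbonyl, the symmetry of 2 about C1 makes the choice of the first enolate irrelevant, and the quaternary C1 rules out aromatisation.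

Step 3
Reactants: 5 di-tert-butyl 2,2,4-trimethyl-6-oxocyclohex-4-ene-1,3-dicarboxylate
Product: 8 tert-butyl 2,6,6-trimethyl-4-oxocyclohex-2-ene-1-carboxylate (racemic), via α-oxoketene 6 (not isolated), via β-keto acid 7 (not isolated)
Conditions: 1,4-dioxane–H2O (9:1), 130 °C, sealed tube
Reagents that add atoms: none
Why: The enolised β-keto tert-butyl ester should lose tert-butanol thermally to α-oxoketene 6, which water traps as β-keto acid 7 that decarboxylates (dealkoxycarbonylation of a β-keto ester); the second tert-butyl ester has no 1,3-keto relationship, cannot take this path and should survive.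

Step 4
Reactants: 8 tert-butyl 2,6,6-trimethyl-4-oxocyclohex-2-ene-1-carboxylate (racemic)
Product: 10 tert-butyl (1R,4R)-4-hydroxy-2,6,6-trimethylcyclohex-2-ene-1-carboxylate, via achiral dienol 9 (not isolated)
Conditions: NADPH-dependent ketoreductase (alcohol dehydrogenase class; chosen by panel screening), NADP+ (cat.), i-PrOH (15% v/v), triethanolamine buffer pH 8.5–9, 35 °C
Reagents that add atoms: none
Why: Proposed new method: the ketoreductase should accept only the enantiomer of 8 with the 6R configuration and deliver hydride from NADPH to one face of the C3 carbonyl (3R by enzyme facial control), while the unreactive enantiomer racemises through achiral dienol 9 because C6–H is both α to the ester and γ to the enone (a vinylogous β-keto ester) and is therefore exchanged by the buffer base, whereas the product, no longer a vinylogous β-keto ester, is configurationally stable; the closest known reaction type is the ketoreductase dynamic kinetic resolution of α-substituted β-keto esters and 2-substituted cyclic ketones, extended here to a stereocentre that is labile through the enone.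

Step 5
Reactants: 10 tert-butyl (1R,4R)-4-hydroxy-2,6,6-trimethylcyclohex-2-ene-1-carboxylate
Product: 11 tert-butyl (1R,4R)-4-{[tert-butyl(dimethyl)silyl]oxy}-2,6,6-trimethylcyclohex-2-ene-1-carboxylate
Conditions: TBSCl, imidazole, DMF, rt
Reagents that add atoms: tert-butyldimethylsilyl chloride (TBSCl), CC(C)(C)[Si](C)(C)Cl
Why: Silylation of the secondary allylic alcohol under imidazole catalysis masks the C3 hydroxyl for the Mitsunobu and carbanion steps without touching either stereocentre.

Step 6
Reactants: 11 tert-butyl (1R,4R)-4-{[tert-butyl(dimethyl)silyl]oxy}-2,6,6-trimethylcyclohex-2-ene-1-carboxylate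
Product: 13 [(1R,4R)-4-{[tert-butyl(dimethyl)silyl]oxy}-2,6,6-trimethylcyclohex-2-en-1-yl]methanol, via aldehyde 12 (not isolated)
Conditions: LiAlH4, THF, 0 → 40 °C; aq. NaOH work-up
Reagents that add atoms: none
Why: Hydride reduction of the ester through aldehyde 12 to the primary alcohol should outrun any enolisation at the adjacent stereocentre, and the silyl ether and the isolated trisubstituted alkene are inert to LiAlH4.

Step 7
Reactants: 13 [(1R,4R)-4-{[tert-butyl(dimethyl)silyl]oxy}-2,6,6-trimethylcyclohex-2-en-1-yl]methanol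
Product: 14 5-({[(1R,4R)-4-{[tert-butyl(dimethyl)silyl]oxy}-2,6,6-trimethylcyclohex-2-en-1-yl]methyl}sulfanyl)-1-phenyl-1H-tetrazole
Conditions: 1-phenyl-1H-tetrazole-5-thiol, PPh3, DIAD, THF, 0 °C → rt
Reagents that add atoms: 1-phenyl-1H-tetrazole-5-thiol, Sc1nnnn1-c1ccccc1
Why: Mitsunobu thioetherification of the primary alcohol with the acidic tetrazole thiol proceeds by SN2 displacement at the CH2 group, so the adjacent stereocentre is untouched.

Step 8
Reactants: 14 5-({[(1R,4R)-4-{[tert-butyl(dimethyl)silyl]oxy}-2,6,6-trimethylcyclohex-2-en-1-yl]methyl}sulfanyl)-1-phenyl-1H-tetrazole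
Product: 16 5-({[(1R,4R)-4-{[tert-butyl(dimethyl)silyl]oxy}-2,6,6-trimethylcyclohex-2-en-1-yl]methyl}sulfonyl)-1-phenyl-1H-tetrazole, via sulfoxide 15 (not isolated)
Conditions: (NH4)6Mo7O24·4H2O (10 mol %), 30% aq. H2O2, EtOH, 0 °C → rt
Reagents that add atoms: hydrogen peroxide, OO
Why: Molybdate-catalysed peroxide oxidation takes the sulfide through sulfoxide 15 to the sulfone and is selective for sulfur over the hindered trisubstituted alkene and the silyl ether.

Step 9
Reactants: 16 5-({[(1R,4R)-4-{[tert-butyl(dimethyl)silyl]oxy}-2,6,6-trimethylcyclohex-2-en-1-yl]methyl}sulfonyl)-1-phenyl-1H-tetrazole (2.3 equiv); 17 crocetindialdehyde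
Product: 19 (3R,6R,3′R,6′R)-3,3′-bis{[tert-butyl(dimethyl)silyl]oxy}-ε,ε-carotene (all-E), via C30 apocarotenal 18 (not isolated)
Conditions: KHMDS (2.3 equiv), THF, −78 °C; then 17 (1.0 equiv), −78 °C → rt, argon, dark; aq. NH4Cl; crude heated in heptane, 90 °C (E/Z equilibration)
Reagents that add atoms: none
Why: In this two-fold Julia–Kocienski olefination the potassium α-sulfonyl carbanion of 16 adds to each aldehyde group of 17 and Smiles rearrangement with loss of SO2 and the tetrazolone anion forms C7=C8 and C7′=C8′, E-selectively for a 1-phenyltetrazolyl sulfone with a potassium counter-ion and with thermal equilibration of any Z isomer, while C6–H is not acidic under these conditions.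

Step 10
Reactants: 19 (3R,6R,3′R,6′R)-3,3′-bis{[tert-butyl(dimethyl)silyl]oxy}-ε,ε-carotene
Product: 21 (3R,6R,3′R,6′R)-ε,ε-carotene-3,3′-diol (all-E; target), via mono-silyl ether 20 (not isolated)
Conditions: TBAF, THF, 0 °C → rt, argon, dark
Reagents that add atoms: none
Why: Fluoride cleaves both silyl ethers under non-acidic conditions that should preserve the acid-sensitive allylic alcohols, the doubly allylic C6–H and the polyene.

**Compound list**
1 | 3,3-dimethylpentanedioic acid (3,3-dimethylglutaric acid) | OC(=O)CC(C)(C)CC(=O)O | starting material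
2 | di-tert-butyl 3,3-dimethylpentanedioate | CC(C)(C)OC(=O)CC(C)(C)CC(=O)OC(C)(C)C | intermediate
3 | methyl but-2-ynoate | CC#CC(=O)OC | starting material
4 | 7-tert-butyl 1-methyl 4-(tert-butoxycarbonyl)-3,5,5-trimethylhept-2-enedioate (Michael adduct, E/Z, racemic; present as its anion) | COC(=O)C=C(C)C(C(=O)OC(C)(C)C)C(C)(C)CC(=O)OC(C)(C)C | intermediate (not isolated)
5 | di-tert-butyl 2,2,4-trimethyl-6-oxocyclohex-4-ene-1,3-dicarboxylate (racemic diastereomer mixture) | CC1=CC(=O)C(C(=O)OC(C)(C)C)C(C)(C)C1C(=O)OC(C)(C)C | intermediate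
6 | tert-butyl 2,6,6-trimethyl-4-oxo-5-(oxomethylidene)cyclohex-2-ene-1-carboxylate (α-oxoketene) | CC1=CC(=O)C(=C=O)C(C)(C)C1C(=O)OC(C)(C)C | intermediate (not isolated)
7 | 3-(tert-butoxycarbonyl)-2,2,4-trimethyl-6-oxocyclohex-4-ene-1-carboxylic acid (β-keto acid) | CC1=CC(=O)C(C(=O)O)C(C)(C)C1C(=O)OC(C)(C)C | intermediate (not isolated)
8 | tert-butyl 2,6,6-trimethyl-4-oxocyclohex-2-ene-1-carboxylate (racemic) | CC1=CC(=O)CC(C)(C)C1C(=O)OC(C)(C)C | intermediate
9 | tert-butyl 4-hydroxy-2,6,6-trimethylcyclohexa-1,3-diene-1-carboxylate (achiral dienol) | CC1=C(C(=O)OC(C)(C)C)C(C)(C)CC(O)=C1 | intermediate (not isolated)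
10 | tert-butyl (1R,4R)-4-hydroxy-2,6,6-trimethylcyclohex-2-ene-1-carboxylate (trans) | CC1=C[C@H](O)CC(C)(C)[C@H]1C(=O)OC(C)(C)C | intermediate
11 | tert-butyl (1R,4R)-4-{[tert-butyl(dimethyl)silyl]oxy}-2,6,6-trimethylcyclohex-2-ene-1-carboxylate | CC1=C[C@H](O[Si](C)(C)C(C)(C)C)CC(C)(C)[C@H]1C(=O)OC(C)(C)C | intermediate
12 | (1R,4R)-4-{[tert-butyl(dimethyl)silyl]oxy}-2,6,6-trimethylcyclohex-2-ene-1-carbaldehyde | CC1=C[C@H](O[Si](C)(C)C(C)(C)C)CC(C)(C)[C@H]1C=O | intermediate (not isolated)
13 | [(1R,4R)-4-{[tert-butyl(dimethyl)silyl]oxy}-2,6,6-trimethylcyclohex-2-en-1-yl]methanol | CC1=C[C@H](O[Si](C)(C)C(C)(C)C)CC(C)(C)[C@H]1CO | intermediate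
14 | 5-({[(1R,4R)-4-{[tert-butyl(dimethyl)silyl]oxy}-2,6,6-trimethylcyclohex-2-en-1-yl]methyl}sulfanyl)-1-phenyl-1H-tetrazole | CC1=C[C@H](O[Si](C)(C)C(C)(C)C)CC(C)(C)[C@H]1CSc1nnnn1-c1ccccc1 | intermediate
15 | 5-({[(1R,4R)-4-{[tert-butyl(dimethyl)silyl]oxy}-2,6,6-trimethylcyclohex-2-en-1-yl]methyl}sulfinyl)-1-phenyl-1H-tetrazole (both configurations at sulfur) | CC1=C[C@H](O[Si](C)(C)C(C)(C)C)CC(C)(C)[C@H]1CS(=O)c1nnnn1-c1ccccc1 | intermediate (not isolated)
16 | 5-({[(1R,4R)-4-{[tert-butyl(dimethyl)silyl]oxy}-2,6,6-trimethylcyclohex-2-en-1-yl]methyl}sulfonyl)-1-phenyl-1H-tetrazole | CC1=C[C@H](O[Si](C)(C)C(C)(C)C)CC(C)(C)[C@H]1CS(=O)(=O)c1nnnn1-c1ccccc1 | intermediate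
17 | crocetindialdehyde, (2E,4E,6E,8E,10E,12E,14E)-2,6,11,15-tetramethylhexadeca-2,4,6,8,10,12,14-heptaenedial | O=C/C(C)=C/C=C/C(C)=C/C=C/C=C(C)/C=C/C=C(C)/C=O | starting material
18 | (2E,4E,6E,8E,10E,12E,14E,16E)-17-[(1R,4R)-4-{[tert-butyl(dimethyl)silyl]oxy}-2,6,6-trimethylcyclohex-2-en-1-yl]-2,6,11,15-tetramethylheptadeca-2,4,6,8,10,12,14,16-octaenal (C30 apocarotenal) | CC1=C[C@H](O[Si](C)(C)C(C)(C)C)CC(C)(C)[C@H]1/C=C/C(C)=C/C=C/C(C)=C/C=C/C=C(C)/C=C/C=C(C)/C=O | intermediate (not isolated)
19 | (3R,6R,3′R,6′R)-3,3′-bis{[tert-butyl(dimethyl)silyl]oxy}-ε,ε-carotene (all-E) | CC1=C[C@H](O[Si](C)(C)C(C)(C)C)CC(C)(C)[C@H]1/C=C/C(C)=C/C=C/C(C)=C/C=C/C=C(C)/C=C/C=C(C)/C=C/[C@H]1C(C)=C[C@H](O[Si](C)(C)C(C)(C)C)CC1(C)C | intermediate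
20 | (3R,6R,3′R,6′R)-3′-{[tert-butyl(dimethyl)silyl]oxy}-ε,ε-caroten-3-ol | CC1=C[C@H](O)CC(C)(C)[C@H]1/C=C/C(C)=C/C=C/C(C)=C/C=C/C=C(C)/C=C/C=C(C)/C=C/[C@H]1C(C)=C[C@H](O[Si](C)(C)C(C)(C)C)CC1(C)C | intermediate (not isolated)
21 | (3R,6R,3′R,6′R)-ε,ε-carotene-3,3′-diol (all-E) | CC1=C[C@H](O)CC(C)(C)[C@H]1/C=C/C(C)=C/C=C/C(C)=C/C=C/C=C(C)/C=C/C=C(C)/C=C/[C@H]1C(C)=C[C@H](O)CC1(C)C | target

Total step count: 10. Longest linear sequence: 10 steps (1 → 21); 3 and 17 are bought.

**Steps most likely to fail**

Step 4 (ketoreductase dynamic kinetic resolution). Racemisation of the slow enantiomer through dienol 9 may be too slow against reduction, so that the process degrades to a simple kinetic resolution, or the enzyme may discriminate poorly between the carbonyl faces or the enantiomers. The fallback sets out from 8 and uses reagent control with recycling. Corey–Bakshi–Shibata reduction with catecholborane and the oxazaborolidine enantiomer that delivers the 4R carbinol (by the usual model the (S)-methyl catalyst, with the alkenyl arm as the large group; toluene, −78 °C) should give 10 together with its C1 epimer tert-butyl (1S,4R)-4-hydroxy-2,6,6-trimethylcyclohex-2-ene-1-carboxylate F1, which chromatography should separate. F1 is returned to the pool by MnO2 oxidation to tert-butyl (1S)-2,6,6-trimethyl-4-oxocyclohex-2-ene-1-carboxylate F2 and racemisation of F2 with DBU to 8. The route is rejoined at 10.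

Step 2 (Michael–Dieckmann annulation). Proton transfer from the propargylic methyl group of 3 to the enolate (allenoate formation and oligomerisation) may compete with conjugate addition, or the sequence may stall after the Michael step because the acyl acceptor is part of a delocalised anion. The fallback sets out from 1 and builds the ring by a different bond set (C3–C4 and C5–C6), with C2–C3 taken from the glutarate. Ac2O at reflux gives 3,3-dimethylglutaric anhydride F3. Opening with t-BuOH (DMAP, Et3N) gives 5-tert-butoxy-3,3-dimethyl-5-oxopentanoic acid F4. Carbonyldiimidazole and N,O-dimethylhydroxylamine hydrochloride give tert-butyl 5-[methoxy(methyl)amino]-3,3-dimethyl-5-oxopentanoate F5. 1-Propynylmagnesium bromide gives tert-butyl 3,3-dimethyl-5-oxooct-6-ynoate F6. t-BuOK in THF/t-BuOH should then close the ring by 6-endo-dig conjugate addition of the ester enolate to the ynone and give 8 directly, bypassing 5 and step 3. The route is rejoined at 8.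

Step 9 (two-fold Julia–Kocienski olefination). The second olefination on the sparingly soluble polyene dialdehyde may remain incomplete, the new C7=C8 bonds may form with low E selectivity, or the polyene may degrade under the strongly basic conditions. The fallback sets out from 13 and replaces the C10 + C20 + C10 plan by a C15 + C10 + C15 Wittig plan. Dess–Martin oxidation gives aldehyde 12, this time isolated. Horner–Wadsworth–Emmons reaction with dimethyl (2-oxopropyl)phosphonate under LiCl/DBU conditions, chosen to spare the α-stereocentre, gives (3E)-4-[(1R,4R)-4-{[tert-butyl(dimethyl)silyl]oxy}-2,6,6-trimethylcyclohex-2-en-1-yl]but-3-en-2-one F7. Vinylmagnesium bromide gives (1E)-1-[(1R,4R)-4-{[tert-butyl(dimethyl)silyl]oxy}-2,6,6-trimethylcyclohex-2-en-1-yl]-3-methylpenta-1,4-dien-3-ol F8. PPh3·HBr in MeOH effects allylic transposition with loss of the silyl group to [(2E,4E)-5-[(1R,4R)-4-hydroxy-2,6,6-trimethylcyclohex-2-en-1-yl]-3-methylpenta-2,4-dien-1-yl]triphenylphosphonium bromide F9. Double Wittig reaction of F9 with purchased (2E,4E,6E)-2,7-dimethylocta-2,4,6-trienedial (NaOMe, CH2Cl2/MeOH), followed by thermal E/Z equilibration in heptane, should give the target. The route is rejoined at 21.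

**Further compounds**
F1 | step 4 | tert-butyl (1S,4R)-4-hydroxy-2,6,6-trimethylcyclohex-2-ene-1-carboxylate | CC1=C[C@H](O)CC(C)(C)[C@@H]1C(=O)OC(C)(C)C
F2 | step 4 | tert-butyl (1S)-2,6,6-trimethyl-4-oxocyclohex-2-ene-1-carboxylate | CC1=CC(=O)CC(C)(C)[C@@H]1C(=O)OC(C)(C)C
F3 | step 2 | 4,4-dimethyloxane-2,6-dione (3,3-dimethylglutaric anhydride) | CC1(C)CC(=O)OC(=O)C1
F4 | step 2 | 5-tert-butoxy-3,3-dimethyl-5-oxopentanoic acid | CC(C)(C)OC(=O)CC(C)(C)CC(=O)O
F5 | step 2 | tert-butyl 5-[methoxy(methyl)amino]-3,3-dimethyl-5-oxopentanoate | CON(C)C(=O)CC(C)(C)CC(=O)OC(C)(C)C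
F6 | step 2 | tert-butyl 3,3-dimethyl-5-oxooct-6-ynoate | CC#CC(=O)CC(C)(C)CC(=O)OC(C)(C)C
F7 | step 9 | (3E)-4-[(1R,4R)-4-{[tert-butyl(dimethyl)silyl]oxy}-2,6,6-trimethylcyclohex-2-en-1-yl]but-3-en-2-one | CC(=O)/C=C/[C@H]1C(C)=C[C@H](O[Si](C)(C)C(C)(C)C)CC1(C)C
F8 | step 9 | (1E)-1-[(1R,4R)-4-{[tert-butyl(dimethyl)silyl]oxy}-2,6,6-trimethylcyclohex-2-en-1-yl]-3-methylpenta-1,4-dien-3-ol (both C3 epimers) | C=CC(C)(O)/C=C/[C@H]1C(C)=C[C@H](O[Si](C)(C)C(C)(C)C)CC1(C)C
F9 | step 9 | [(2E,4E)-5-[(1R,4R)-4-hydroxy-2,6,6-trimethylcyclohex-2-en-1-yl]-3-methylpenta-2,4-dien-1-yl]triphenylphosphonium bromide | [Br-].C/C(=C\C[P+](c1ccccc1)(c1ccccc1)c1ccccc1)/C=C/[C@H]1C(C)=C[C@H](O)CC1(C)C
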